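Over the first 9.7 min the cedar flask climbs to 9.9 mM of X and reads the same at 7.8 min, although 40.1 mM of J and 10.1 mM of E, in whatever form, remain of its charge. That reading stands close to half of the E charged, so each X seems to cost about two E and not the one of the overall equation.

| flask | J | E | time |
|---|---|---|---|
| larch | 50.0 mM | 40.0 mM |  |
| maple | 20.0 mM | 10.0 mM |  |
| cedar | 50.0 mM | 20.0 mM |  |
| ash | 25.0 mM | 40.0 mM |  |
| alder | 50.0 mM | 40.0 mM | 29 min |

| run | time / min | [X] / mM |
|---|---|---|
| larch run | 1.9 | 8.7 |
| larch run | 3.9 | 13.4 |
| larch run | 5.8 | 16.8 |
| larch run | 7.8 | 18.2 |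
| larch run | 9.7 | 20.9 |
| maple run | 1.9 | 0.7 |
| maple run | 3.9 | 2.6 |
| maple run | 5.8 | 2.7 |
| maple run | 7.8 | 3.7 |
| maple run | 9.7 | 4.4 |
| cedar run | 1.9 | 5.1 |
| cedar run | 3.9 | 7.9 |
| cedar run | 5.8 | 9.3 |
| cedar run | 7.8 | 9.9 |
| cedar run | 9.7 | 9.9 |
| ash run | 1.9 | 5.2 |
| ash run | 3.9 | 9.6 |
| ash run | 5.8 | 11.4 |
| ash run | 7.8 | 13.4 |
| ash run | 9.7 | 15.0 |

(each reading ± 0.4 mM)

- Overall: J + E -> X.
- Constant volume, constant temperature.
- What is held in complexes is read along with the free species.
- "The second partner" is E.
- An order is taken over about fifteen percent of the charge, up and down.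

* the power of [J] that the first rate follows, about the charge of the larch run; measure it at two percent of J made into X (one fixed amount of X, the same in the runs compared)
* the power of [E] that the first rate follows, about the charge of the larch run; measure it at two percent of J made into X
* X in the alder run at 29 min, as a share of the J charged

Two extreme versions of the larch charge, which the alder flask repeats, can be solved in the head. In the loose version nothing holds E, one E goes per X, and E is the limiting reagent, so X runs toward 40.0 mM, which is 80.0% of the J charged. In the tight version every X takes a second E out for good, so X stops at 20.0 mM, half the E charged: the tight ceiling, here 40.0% of the J.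

The real flask lies between them. The cedar reading, close to its own ceiling of 10.0 mM, puts it toward the tight end. But the last larch reading, 20.9 mM, stands 2.25 standard deviations above the ceiling, and a hold that is an equilibrium lets X creep past. The reckoning here therefore puts the alder flask at 29 min above 40.0%, in the lower part of the range up to 80.0%.

The forecast gives orders of 0.9 in J and 1 in E, and 41.5% for the alder flask, which “should sit on the plateau”, a figure 1.5 percentage points above the tight share.

The alder flask gives 53.8% of its J at 29 min, with orders of 0.69 in J and 1.0 in E.

    J + E → X + L (5.838 M⁻¹ min⁻¹)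
    E + L ⇌ EL, settled at all times (292.0 M⁻¹)
    2 J ⇌ J2, settled at all times (18.50 M⁻¹)

The second E sits in EL, an equilibrium hold with K1 of 292 M⁻¹. The larch flask, of the same charge, has made half of its J by 21.1 min. The X of the alder flask, 26.9 mM, is 1.34 times the tight ceiling of 20.0 mM. The cedar flask passes its own ceiling of 10.0 mM as well, having made 12.5 mM of X, a quarter of its J, by 13.9 min.

(The earlier runs and the new flask are calculated from invented constants; scatter was added.)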